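Time looks like the lever in this flask, since its 15 h runs far beyond the 90.0 min of the last reading of the earlier run, epsilon. So the end state comes first.

- epsilon: free monomer 0.36 M (fed, over 2.0 min); transfer agent 0.072 M; initiator 1 mM; run made earlier; the fed solution adds 0.50 times the starting volume
- flask: free monomer 0.24 M (fed, over 2.0 min); transfer agent 0.0720 M; initiator 1.0 mM; time 15 h; the fed solution adds 0.50 times the starting volume

- epsilon (time / min: monomer in chains / %, uncatalysed product / %): 8.00: 41.7, 21.9; 15.0: 56.5, 27.0; 40.0: 63.0, 35.6; 90.0: 61.2, 39.1

(scatter of a reading: 1 percentage point)

- amounts are per litre of the starting volume; all of the dose is in the solution fed

1. monomer in chains at 15 h, in percent of the free monomer charged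
2. uncatalysed product at 15 h, in percent of the free monomer charged
3. amount of monomer in chains if the flask were left three thousand times as long, in percent of the free monomer charged

Turn the question round: a drain of chains into uncatalysed product over such a time would have to begin as a fall of the chains in epsilon. They read 63.0%, then 61.2%, a drop of 1.8 percentage points, while the difference of two readings scatters by 1.4 points. That is a weak sign of a fall. At the last epsilon reading the two products sum to 100%, so free monomer in epsilon stands near zero within scatter.

My own reckoning takes the chains as stable. The end state is then described by the end split, a selectivity factor: monomer in chains over uncatalysed product at the end of a run, read from the last epsilon reading as 1.57. If both routes are first order in free monomer, the split does not follow its charge, and this flask has the transfer agent and initiator of epsilon. So I expect in this flask 61.1% in chains and 38.9% as product, with the same chains in the long run.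

The forecast differs: 14% in chains (3% to 42%), 86% as product and 0% in the long run, on the ground that “chains hold a small equilibrium free monomer”.

The flask gives 60.3% in chains, 39.7% as product and 60.3% in the long run. The chains of the flask stand at 60.3% at 7.50 h and 60.3% at 150 h.

    free monomer + initiator → living end + monomer in chains (k = 4.90 /M/min)
    living end + transfer agent → dead chain (kL = 1.50 /M/min)
    free monomer → uncatalysed product (k = 0.0450 /min)
    free monomer + living end → monomer in chains + living end, rate k4*[living end]*[free monomer] (k = 210 /M/min)

The end split of the flask is 1.52, beside the 1.57 read from epsilon. Taking the split as inversely proportional to [transfer agent], a neighbouring flask with 0.12 M of transfer agent has 0.939, hence 48.4% in chains. The simulation of that neighbouring flask gives 51.2%.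

The runs were computed from invented constants, and the scatter is random.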